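**Plan**
- Retrosynthesis: after the three phenol protecting groups, ring C (the pyran) is cut in one stroke at C3–C4 and at O1–C8a. This leaves ring B carrying O1–C2–C3 as an (S)-aryl oxirane, and ring A carrying C4 as a 2-fluorobenzyl metal.
- Enabling feature: O1–C2–C3 is an epoxide in disguise (C3 electrophilic, O1 an alkoxide once C3 is attacked). C4–C4a–C8a of the resorcinol-type ring A can carry the matching polarity (benzylic C4 as a Grignard carbon, C8a as a fluoride-bearing SNAr site). The two three-atom units close ring C in a [3+3] sense, and the fluorine helper is lost in the same step.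
- Further back, the oxirane is cut to an aryl chloromethyl ketone and then to an aldehyde, and the two aryl–prenyl bonds are cut to a 2,3-dibromide made from 5-bromovanillin.
- Forward order: ring B is fully substituted first (bromination, protecting-group change, double prenylation), then its formyl carbon is turned into the oxirane. Ring A is prepared separately in three steps, ring C is formed in the last step but one, and the MOM groups are removed at the end.
- Stereochemistry: the single stereocenter C2 is set by asymmetric transfer hydrogenation of the chloroketone. It is carried through epoxide, annulation and deprotection with its C–O bond intact.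

Key step: step 11

Assumption: the sense of induction in step 7 is taken from the usual behaviour of RuCl(arene)(TsDPEN) catalysts with aryl ketones (aryl group in the CH/π position); the other ligand enantiomer would be used if the chlorohydrin proved to have the opposite configuration.

**Step 1**
Reactants: 1 5-bromovanillin (3-bromo-4-hydroxy-5-methoxybenzaldehyde)
Product: 2 2,3-dibromo-4-hydroxy-5-methoxybenzaldehyde
Conditions: Br2 (1.2 equiv), Fe powder (cat.), AcOH, rt → 60 °C
Reagents that add atoms: bromine, BrBr
Why: Electrophilic aromatic bromination, which should take the only open position para to the methoxy group (next to the formyl group), a known conversion of bromovanillins.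

**Step 2**
Reactants: 2 2,3-dibromo-4-hydroxy-5-methoxybenzaldehyde
Product: 3 2,3-dibromo-4,5-dihydroxybenzaldehyde
Conditions: AlCl3 (1.2 equiv), pyridine (4 equiv), CH2Cl2, reflux; then 1 M HCl
Reagents that add atoms: none
Why: Lewis-acid-assisted O-demethylation of an ortho-hydroxyanisole, in which the aluminium chelate of the guaiacol unit activates the methyl group for transfer to pyridine, the standard way from bromovanillins to bromocatechol aldehydes.

**Step 3**
Reactants: 3 2,3-dibromo-4,5-dihydroxybenzaldehyde
Product: 4 2,3-dibromo-4,5-bis(methoxymethoxy)benzaldehyde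
Conditions: NaH (2.4 equiv), DMF, 0 °C; MOMCl (2.6 equiv), 0 °C → rt
Reagents that add atoms: chloromethyl methyl ether (MOMCl), COCCl
Why: Williamson-type O-alkylation of both phenoxides, giving acetal protecting groups that should survive the organometallic and strongly basic steps ahead.

**Step 4**
Reactants: 4 2,3-dibromo-4,5-bis(methoxymethoxy)benzaldehyde
Product: 5 4,5-bis(methoxymethoxy)-2,3-bis(3-methylbut-2-en-1-yl)benzaldehyde
Conditions: tributyl(prenyl)stannane (3 equiv), Pd2(dba)3 (5 mol %), P(t-Bu)3 (20 mol %), CsF (4 equiv), dioxane, 100 °C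
Reagents that add atoms: tributyl(3-methylbut-2-en-1-yl)stannane, CC(C)=CC[Sn](CCCC)(CCCC)CCCC
Why: Twofold Stille coupling, in which the bromide ortho to the formyl group is activated for oxidative addition, the bulky electron-rich phosphine should drive the second, hindered coupling, and reductive elimination from the less hindered allyl terminus should give the linear prenyl groups while the allylstannane leaves the aldehyde alone.

**Step 5**
Reactants: 5 4,5-bis(methoxymethoxy)-2,3-bis(3-methylbut-2-en-1-yl)benzaldehyde
Product: 6 racemic 2-chloro-1-[4,5-bis(methoxymethoxy)-2,3-bis(3-methylbut-2-en-1-yl)phenyl]ethan-1-ol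
Conditions: ICH2Cl (1.5 equiv), MeLi·LiBr (1.4 equiv), THF, −78 °C; then AcOH, −78 °C
Reagents that add atoms: chloroiodomethane, ClCI
Why: Carbonyl addition of chloromethyllithium generated by iodine–lithium exchange in the presence of the aldehyde (exchange outruns direct addition of MeLi), with a cold acidic quench that keeps the chlorohydrin from closing to the racemic epoxide.

**Step 6**
Reactants: 6 racemic 2-chloro-1-[4,5-bis(methoxymethoxy)-2,3-bis(3-methylbut-2-en-1-yl)phenyl]ethan-1-ol
Product: 7 2-chloro-1-[4,5-bis(methoxymethoxy)-2,3-bis(3-methylbut-2-en-1-yl)phenyl]ethan-1-one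
Conditions: Dess–Martin periodinane (1.3 equiv), CH2Cl2, 0 °C → rt
Reagents that add atoms: none
Why: Dess–Martin oxidation of a secondary benzylic alcohol, a hypervalent-iodine oxidation that should leave the prenyl double bonds, the MOM acetals and the alkyl chloride untouched.

**Step 7**
Reactants: 7 2-chloro-1-[4,5-bis(methoxymethoxy)-2,3-bis(3-methylbut-2-en-1-yl)phenyl]ethan-1-one
Product: 9 (S)-2-[4,5-bis(methoxymethoxy)-2,3-bis(3-methylbut-2-en-1-yl)phenyl]oxirane, via (S)-chlorohydrin 8 (not isolated)
Conditions: RuCl(p-cymene)[(R,R)-TsDPEN] (1 mol %), HCO2H/Et3N (5:2), EtOAc, rt; then 2 M NaOH, i-PrOH, 0 °C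
Reagents that add atoms: none
Why: Noyori asymmetric transfer hydrogenation of an aryl chloromethyl ketone, in which the (R,R)-ligand should deliver hydride to the face that gives the (S)-chlorohydrin, followed by Williamson ring closure at the CH2Cl carbon, which does not touch the new stereocenter; no borane is present that could hydroborate the prenyl groups.

**Step 8**
Reactants: 10 2-fluoro-4-hydroxybenzaldehyde
Product: 11 2-fluoro-4-(methoxymethoxy)benzaldehyde
Conditions: NaH (1.2 equiv), DMF, 0 °C; MOMCl (1.3 equiv), 0 °C → rt
Reagents that add atoms: chloromethyl methyl ether (MOMCl), COCCl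
Why: Williamson-type O-alkylation of the phenoxide at low temperature, where the fluoride ortho to the formyl group should not yet be displaced.

**Step 9**
Reactants: 11 2-fluoro-4-(methoxymethoxy)benzaldehyde
Product: 12 [2-fluoro-4-(methoxymethoxy)phenyl]methanol
Conditions: NaBH4, MeOH, 0 °C
Reagents that add atoms: none
Why: Borohydride reduction of an aromatic aldehyde to the benzylic alcohol.

**Step 10**
Reactants: 12 [2-fluoro-4-(methoxymethoxy)phenyl]methanol
Product: 13 1-(chloromethyl)-2-fluoro-4-(methoxymethoxy)benzene
Conditions: PPh3, N-chlorosuccinimide, THF, 0 °C → rt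
Reagents that add atoms: N-chlorosuccinimide, O=C1CCC(=O)N1Cl
Why: Appel-type chlorination through the alkoxyphosphonium salt under non-acidic conditions that spare the MOM acetal.

**Step 11**
Reactants: 13 1-(chloromethyl)-2-fluoro-4-(methoxymethoxy)benzene; 9 (S)-2-[4,5-bis(methoxymethoxy)-2,3-bis(3-methylbut-2-en-1-yl)phenyl]oxirane
Product: 16 (2R)-2-[4,5-bis(methoxymethoxy)-2,3-bis(3-methylbut-2-en-1-yl)phenyl]-7-(methoxymethoxy)chromane, via benzylmagnesium chloride 14 (not isolated), via chloromagnesium alkoxide 15 (not isolated)
Conditions: 13 (1.5 equiv), Mg turnings, THF, 0 °C; CuBr·SMe2 (10 mol %), 9, THF, −40 → 0 °C; then t-BuOK (3 equiv), DMF, 60 °C, same flask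
Reagents that add atoms: none
Why: The benzylic Grignard reagent 14, as its benzylcopper species, opens the (S)-epoxide 9 by SN2 attack at the unsubstituted CH2 carbon (C3–C4 bond) to give alkoxide 15, which after exchange to the potassium alkoxide displaces the ortho fluoride of ring A by addition–elimination (O1–C8a bond). The closest known reaction types are the copper-catalysed opening of terminal aryl epoxides by benzyl Grignard reagents and the intramolecular SNAr etherification of 3-(2-fluoroaryl)propan-1-olates to chromans. Ring C is closed in a 6-exo-trig manner, the alkoxide oxygen adding to the fluorine-bearing ring carbon and fluoride leaving from the Meisenheimer-type intermediate. No new stereocenter is formed: C2 is the epoxide carbon whose C–O bond is never broken, so the (S)-epoxide is carried over as the (2R)-flavan, the descriptor changing only through the CIP priorities. The step needs attack at the terminal and not the benzylic epoxide carbon, which the soft copper nucleophile at low temperature, the ortho prenyl group beside the benzylic carbon and the 4-OMOM group of ring B (twisted out of conjugation by its two neighbours, so a weak donor) should secure. In the closure only the fluorine ortho to the tether is within reach of the alkoxide, and the meta OMOM group of ring A leaves that carbon electrophilic enough.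

**Step 12**
Reactants: 16 (2R)-2-[4,5-bis(methoxymethoxy)-2,3-bis(3-methylbut-2-en-1-yl)phenyl]-7-(methoxymethoxy)chromane
Product: 17 (+)-(2R)-kazinol I, 5-[(2R)-7-hydroxy-3,4-dihydro-2H-chromen-2-yl]-3,4-bis(3-methylbut-2-en-1-yl)benzene-1,2-diol
Conditions: HCl (ca. 1 M in MeOH), THF, rt → 40 °C, argon
Reagents that add atoms: none
Why: Acid-catalysed acetal exchange of the three aryl MOM ethers with methanol, for which dilute acid at low temperature is the usual way to free ortho-prenylphenols without cyclisation of the prenyl group onto the phenol or ionisation of the C2–O bond.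

**Compound list**
1 | 5-bromovanillin (3-bromo-4-hydroxy-5-methoxybenzaldehyde) | COc1cc(C=O)cc(Br)c1O | starting material
2 | 2,3-dibromo-4-hydroxy-5-methoxybenzaldehyde | COc1cc(C=O)c(Br)c(Br)c1O | intermediate
3 | 2,3-dibromo-4,5-dihydroxybenzaldehyde | O=Cc1cc(O)c(O)c(Br)c1Br | intermediate
4 | 2,3-dibromo-4,5-bis(methoxymethoxy)benzaldehyde | O=Cc1cc(OCOC)c(OCOC)c(Br)c1Br | intermediate
5 | 4,5-bis(methoxymethoxy)-2,3-bis(3-methylbut-2-en-1-yl)benzaldehyde | O=Cc1cc(OCOC)c(OCOC)c(CC=C(C)C)c1CC=C(C)C | intermediate
6 | racemic 2-chloro-1-[4,5-bis(methoxymethoxy)-2,3-bis(3-methylbut-2-en-1-yl)phenyl]ethan-1-ol | OC(CCl)c1cc(OCOC)c(OCOC)c(CC=C(C)C)c1CC=C(C)C | intermediate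
7 | 2-chloro-1-[4,5-bis(methoxymethoxy)-2,3-bis(3-methylbut-2-en-1-yl)phenyl]ethan-1-one | O=C(CCl)c1cc(OCOC)c(OCOC)c(CC=C(C)C)c1CC=C(C)C | intermediate
8 | (1S)-2-chloro-1-[4,5-bis(methoxymethoxy)-2,3-bis(3-methylbut-2-en-1-yl)phenyl]ethan-1-ol (formed in the flask in step 7) | CC(C)=CCc1c([C@H](O)CCl)cc(OCOC)c(OCOC)c1CC=C(C)C | intermediate
9 | (S)-2-[4,5-bis(methoxymethoxy)-2,3-bis(3-methylbut-2-en-1-yl)phenyl]oxirane | CC(C)=CCc1c([C@H]2CO2)cc(OCOC)c(OCOC)c1CC=C(C)C | intermediate
10 | 2-fluoro-4-hydroxybenzaldehyde | O=Cc1ccc(O)cc1F | starting material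
11 | 2-fluoro-4-(methoxymethoxy)benzaldehyde | O=Cc1ccc(OCOC)cc1F | intermediate
12 | [2-fluoro-4-(methoxymethoxy)phenyl]methanol | OCc1ccc(OCOC)cc1F | intermediate
13 | 1-(chloromethyl)-2-fluoro-4-(methoxymethoxy)benzene | ClCc1ccc(OCOC)cc1F | intermediate
14 | [2-fluoro-4-(methoxymethoxy)benzyl]magnesium chloride (formed in the flask in step 11) | Cl[Mg]Cc1ccc(OCOC)cc1F | intermediate
15 | chloromagnesium (1R)-1-[4,5-bis(methoxymethoxy)-2,3-bis(3-methylbut-2-en-1-yl)phenyl]-3-[2-fluoro-4-(methoxymethoxy)phenyl]propan-1-olate (formed in the flask in step 11) | CC(C)=CCc1c([C@H](O[Mg]Cl)CCc2ccc(OCOC)cc2F)cc(OCOC)c(OCOC)c1CC=C(C)C | intermediate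
16 | (2R)-2-[4,5-bis(methoxymethoxy)-2,3-bis(3-methylbut-2-en-1-yl)phenyl]-7-(methoxymethoxy)chromane | CC(C)=CCc1c([C@H]2CCc3ccc(OCOC)cc3O2)cc(OCOC)c(OCOC)c1CC=C(C)C | intermediate
17 | (+)-(2R)-kazinol I | CC(C)=CCc1c([C@H]2CCc3ccc(O)cc3O2)cc(O)c(O)c1CC=C(C)C | target

**Step count**
Total: 12 steps. Longest linear sequence: 9 steps (steps 1–7, 11 and 12, from 5-bromovanillin); the ring A branch (steps 8–10) joins at step 11.

**Steps most likely to fail**

Step 11. What may go wrong: the organometallic may attack the benzylic epoxide carbon; magnesium halide may trigger a hydride shift of the electron-rich aryl epoxide to the arylacetaldehyde before the terminal opening; or the excess base may move the prenyl double bonds into conjugation during the closure. The fallback makes the two bonds one after the other from 5 and 13 by known chemistry. Aldehyde 5 with MeMgBr in THF should give the racemic 1-[4,5-bis(methoxymethoxy)-2,3-bis(3-methylbut-2-en-1-yl)phenyl]ethan-1-ol F1, and Dess–Martin oxidation the corresponding methyl ketone F2. Its lithium enolate (LDA, THF, −78 °C) is alkylated with the benzylic chloride 13 to the 1,3-diarylpropan-1-one F3. Corey–Bakshi–Shibata reduction with the (S)-oxazaborolidine and catecholborane (chosen over BH3 to spare the prenyl groups) should give the (1R)-1,3-diarylpropan-1-ol F4. F4 is closed by SNAr with KHMDS and 18-crown-6 in THF at 50 °C, which rejoins the route at 16.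

Step 4. What may go wrong: stalling after the first coupling at the bromide flanked by the new prenyl group and the MOM ether, protodebromination, or allyl transposition to the branched 1,1-dimethylallyl isomer. The fallback sets out from 4. NaBH4 reduction gives [2,3-dibromo-4,5-bis(methoxymethoxy)phenyl]methanol F5, in which no aldehyde restricts the choice of allyl metal. Twofold Negishi coupling with prenylzinc bromide (Pd(OAc)2, a bulky biaryl dialkylphosphine such as XPhos, THF, rt) has precedent for linear-selective prenylation and transmetalates much faster than tin; it should give [4,5-bis(methoxymethoxy)-2,3-bis(3-methylbut-2-en-1-yl)phenyl]methanol F6. MnO2 in CH2Cl2 returns the route to aldehyde 5.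

Step 7. What may go wrong: slow or poorly face-selective hydride transfer to the ortho-substituted ketone, or loss of the acid- and silica-sensitive electron-rich aryl epoxide by ring opening or rearrangement during closure and isolation. The fallback sets out from aldehyde 5. Corey–Chaykovsky methylenation (trimethylsulfonium iodide, NaH, DMSO/THF) should give the racemic 2-[4,5-bis(methoxymethoxy)-2,3-bis(3-methylbut-2-en-1-yl)phenyl]oxirane F7 in one step. Jacobsen hydrolytic kinetic resolution with (S,S)-(salen)Co(OAc), a complex of trivalent cobalt (0.55 equiv H2O, THF, 0 °C → rt), is expected by analogy with simple terminal epoxides to hydrolyse the (R)-enantiomer and leave the (S)-epoxide 9. This costs half the material, but steps 5 and 6 are then not needed.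

**Further compounds**
F1 | step 11 | racemic 1-[4,5-bis(methoxymethoxy)-2,3-bis(3-methylbut-2-en-1-yl)phenyl]ethan-1-ol | CC(O)c1cc(OCOC)c(OCOC)c(CC=C(C)C)c1CC=C(C)C
F2 | step 11 | 1-[4,5-bis(methoxymethoxy)-2,3-bis(3-methylbut-2-en-1-yl)phenyl]ethan-1-one | CC(=O)c1cc(OCOC)c(OCOC)c(CC=C(C)C)c1CC=C(C)C
F3 | step 11 | 1-[4,5-bis(methoxymethoxy)-2,3-bis(3-methylbut-2-en-1-yl)phenyl]-3-[2-fluoro-4-(methoxymethoxy)phenyl]propan-1-one | O=C(CCc1ccc(OCOC)cc1F)c1cc(OCOC)c(OCOC)c(CC=C(C)C)c1CC=C(C)C
F4 | step 11 | (1R)-1-[4,5-bis(methoxymethoxy)-2,3-bis(3-methylbut-2-en-1-yl)phenyl]-3-[2-fluoro-4-(methoxymethoxy)phenyl]propan-1-ol | CC(C)=CCc1c([C@H](O)CCc2ccc(OCOC)cc2F)cc(OCOC)c(OCOC)c1CC=C(C)C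
F5 | step 4 | [2,3-dibromo-4,5-bis(methoxymethoxy)phenyl]methanol | OCc1cc(OCOC)c(OCOC)c(Br)c1Br
F6 | step 4 | [4,5-bis(methoxymethoxy)-2,3-bis(3-methylbut-2-en-1-yl)phenyl]methanol | OCc1cc(OCOC)c(OCOC)c(CC=C(C)C)c1CC=C(C)C
F7 | step 7 | racemic 2-[4,5-bis(methoxymethoxy)-2,3-bis(3-methylbut-2-en-1-yl)phenyl]oxirane | CC(C)=CCc1c(C2CO2)cc(OCOC)c(OCOC)c1CC=C(C)C
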